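**Strategy.** The target is cut at the biaryl bond into a tetralin (cycloolivil-type) half and an oxolane half, both drawn from one open-chain tetrol made from (S)-malic acid. The oxolane is closed by its O1–C2 bond: a γ-silyloxy aryl ketone undergoes Lewis-acid reductive cycloetherification, in which the C5 oxygen adds to the C2 carbonyl and hydride then enters the cyclic 2-aryl oxocarbenium ion from the face of the C4 hydroxyl, away from the C3 and C4 carbon substituents. One operation thus forms the ring and the contra-thermodynamic all-cis C2/C3/C4 array. The same tetrol gives the tetralin by Friedel–Crafts closure; Suzuki coupling joins the halves.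

Key step: step 12

Remark on the chemistry: the SMILES is read as drawn, so the oxolane half is (2R,3R,4S), with the aryl group at C2 cis to the C3 hydroxymethyl and C4 arylmethyl groups (the C2 epimer of an olivil unit), and the tetralin half has the cycloolivil configuration. Oxolane atoms are numbered O1, C2 (aryl), C3 (CH2OH), C4 (OH, arylmethyl), C5 (CH2); the same numbers are kept for these atoms in open-chain precursors.

**Route**

Step 1
Reactants: 1 (4-benzyloxy-3-methoxyphenyl)methanol
Product: 2 4-benzyloxy-3-methoxybenzyl bromide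
Conditions: PBr3 (0.4 equiv), CH2Cl2, 0 °C; used crude
Reagents that add atoms: phosphorus tribromide, BrP(Br)Br
Why: Conversion of a primary benzylic alcohol into the bromide with PBr3; the aryl ethers are inert at 0 °C.

Step 2
Reactants: 3 (S)-malic acid
Product: 4 2-[(2S,4S)-2-tert-butyl-5-oxo-1,3-dioxolan-4-yl]acetic acid
Conditions: pivalaldehyde, TsOH·H2O (cat.), H2SO4 (cat.), pentane, reflux, Dean–Stark; recrystallisation
Reagents that add atoms: pivalaldehyde, CC(C)(C)C=O
Why: Acid-catalysed acetalisation of the α-hydroxy acid (Seebach dioxolanone, self-regeneration of stereocentres); the cis acetal is the thermodynamic, crystalline isomer, so the acetal centre is set by the malic acid centre.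

Step 3
Reactants: 4 2-[(2S,4S)-2-tert-butyl-5-oxo-1,3-dioxolan-4-yl]acetic acid; 2 4-benzyloxy-3-methoxybenzyl bromide
Product: 5 2-[(2S,4S)-4-(4-benzyloxy-3-methoxybenzyl)-2-tert-butyl-5-oxo-1,3-dioxolan-4-yl]acetic acid
Conditions: LiN(SiMe3)2 (2.2 equiv), THF, −78 °C; then 2, −78 to −30 °C; aq. HCl work-up
Reagents that add atoms: none
Why: Alkylation of the carboxylate–dioxolanone enolate dianion (Seebach alkylation); the bromide enters anti to the tert-butyl group, so the arylmethyl group replaces H with retention and fixes the future C4 as S.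

Step 4
Reactants: 5 2-[(2S,4S)-4-(4-benzyloxy-3-methoxybenzyl)-2-tert-butyl-5-oxo-1,3-dioxolan-4-yl]acetic acid
Product: 7 (4S)-4-(4-benzyloxy-3-methoxybenzyl)-4-hydroxyoxolan-2-one, via dihydroxy acid 6 (not isolated)
Conditions: NaH (1.0 equiv), THF, 0 °C; LiBH4 (3 equiv), THF, 0 °C to rt; then 2 M HCl, rt
Reagents that add atoms: none
Why: LiBH4 reduces the acylal-type dioxolanone carbonyl but not the sodium carboxylate, the acetal collapses (pivalaldehyde is reduced to neopentyl alcohol), and acid lactonises 6 through its primary hydroxyl (hydride reduction, then γ-lactonisation); the quaternary centre is untouched.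

Step 5
Reactants: 8 5-bromovanillin
Product: 9 4-benzyloxy-3-bromo-5-methoxybenzaldehyde
Conditions: BnBr (1.1 equiv), K2CO3, DMF, rt
Reagents that add atoms: benzyl bromide, BrCc1ccccc1
Why: Williamson ether synthesis on the phenoxide; the aldehyde is inert.

Step 6
Reactants: 7 (4S)-4-(4-benzyloxy-3-methoxybenzyl)-4-hydroxyoxolan-2-one; 9 4-benzyloxy-3-bromo-5-methoxybenzaldehyde
Product: 10 (3R,4S)-3-[(4-benzyloxy-3-bromo-5-methoxyphenyl)(hydroxy)methyl]-4-(4-benzyloxy-3-methoxybenzyl)-4-hydroxyoxolan-2-one (carbinol epimers)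
Conditions: KN(SiMe3)2 (2.2 equiv), THF, −78 °C; then 9, −78 °C; AcOH quench at −78 °C
Reagents that add atoms: none
Why: Aldol addition of the alkoxide–enolate dianion (Fráter–Seebach-type dianion) to a non-enolisable aldehyde; the aldehyde should enter anti to the arylmethyl group and syn to the metal alkoxide that delivers it, setting C3 (R), while the carbinol centre forms as a mixture that both later branches erase.

Step 7
Reactants: 10 aldol lactone (carbinol epimers)
Product: 11 (2S,3R)-3-[(4-benzyloxy-3-bromo-5-methoxyphenyl)(hydroxy)methyl]-2-(4-benzyloxy-3-methoxybenzyl)butane-1,2,4-triol (tetrol, carbinol epimers)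
Conditions: LiBH4 (4 equiv), THF/MeOH, 0 °C to rt
Reagents that add atoms: none
Why: Hydride reduction of the lactone to the diol; LiBH4 leaves the aryl bromide and benzyl ethers alone and touches no stereocentre.

Step 8
Reactants: 11 tetrol
Product: 12 (2S,3S,4S)-6-benzyloxy-4-(4-benzyloxy-3-bromo-5-methoxyphenyl)-2,3-bis(hydroxymethyl)-7-methoxy-1,2,3,4-tetrahydronaphthalen-2-ol
Conditions: BF3·OEt2 (3 equiv), CH2Cl2, 0 °C to rt
Reagents that add atoms: none
Why: Intramolecular Friedel–Crafts alkylation (the olivil-to-cycloolivil mode): either carbinol epimer ionises, the cation is captured by the arylmethyl ring para to its methoxy group, reversible oxolane formation through the C5 hydroxyl drains into the tetralin, and the aryl group settles trans to the neighbouring hydroxymethyl group (pseudoequatorial in the chair-like closure).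

Step 9
Reactants: 12 tetralin bromide
Product: 13 pinacol boronate of 12 (Br replaced by 4,4,5,5-tetramethyl-1,3,2-dioxaborolan-2-yl)
Conditions: B2pin2 (1.5 equiv), PdCl2(dppf) (5 mol %), KOAc (3 equiv), 1,4-dioxane, 90 °C
Reagents that add atoms: bis(pinacolato)diboron, CC1(C)OB(OC1(C)C)B1OC(C)(C)C(C)(C)O1
Why: Miyaura borylation of the aryl bromide; free alcohols and benzyl ethers are tolerated.

Step 10
Reactants: 11 tetrol
Product: 14 1,4-bis-O-triethylsilyl ether of 11 (both primary hydroxyls silylated)
Conditions: Et3SiCl (2.2 equiv), imidazole, DMF, −20 °C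
Reagents that add atoms: chlorotriethylsilane, CC[Si](Cl)(CC)CC
Why: Silylation selective for the two primary hydroxyls over the hindered secondary benzylic and the tertiary hydroxyl.

Step 11
Reactants: 14 bis-silyl ether
Product: 15 (2S,3S)-1-(4-benzyloxy-3-bromo-5-methoxyphenyl)-3-(4-benzyloxy-3-methoxybenzyl)-3-hydroxy-4-(triethylsilyloxy)-2-[(triethylsilyloxy)methyl]butan-1-one
Conditions: Dess–Martin periodinane (1.3 equiv), NaHCO3, CH2Cl2, 0 °C to rt
Reagents that add atoms: none
Why: Dess–Martin oxidation of the only oxidisable hydroxyl (the benzylic carbinol, both epimers converge); buffered, non-basic conditions spare the silyl ethers and the C3 centre α to the new ketone.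

Step 12
Reactants: 15 γ-silyloxy aryl ketone
Product: 18 (3S,4R,5R)-5-(4-benzyloxy-3-bromo-5-methoxyphenyl)-3-(4-benzyloxy-3-methoxybenzyl)-4-(hydroxymethyl)oxolan-3-ol, via oxocarbenium triflate 16 (not isolated), via triethylsilyl ether 17 (not isolated)
Conditions: Et3SiH (4 equiv), Me3SiOTf (0.2 equiv), CH2Cl2, −78 to −45 °C; then Bu4NF (2.5 equiv), THF, 0 °C
Reagents that add atoms: none
Why: Silyl triflate activates the aryl ketone, the C5 silyl ether oxygen adds to C2 and loses its silyl group, the cyclic silyl ketal ionises to the 2-aryl oxocarbenium ion 16, and Et3SiH delivers hydride to C2 to give 17; fluoride then frees the hydroxymethyl group. This is the Lewis-acid reductive etherification of silyloxy ketones, the same manifold as the silane reduction of cyclic hemiketals used for 2,3-cis 2-aryl oxolanes. The oxolane ring closes by O1–C2 bond formation in a 5-exo-trig mode. The new C2 centre (R) is controlled by the ring substituents: in the envelope with the C4 hydroxyl pseudoaxial and the C4 arylmethyl group pseudoequatorial, inside attack puts hydride cis to the C4 oxygen and trans to the C3 and C4 carbon substituents, so the aryl group ends cis to them. The step needs kinetic facial selectivity and no ionisation of the product; the matched bias of C3 and C4, the low temperature, catalytic acid and excess silane should secure this, and a four-membered closure from the C3 silyloxymethyl oxygen cannot compete.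

Step 13
Reactants: 18 oxolane bromide; 13 tetralin boronate
Product: 19 tetra-O-benzyl ether of the target (all four phenols benzylated)
Conditions: Pd(OAc)2 (5 mol %), SPhos (10 mol %), K3PO4 (3 equiv), toluene/H2O (10:1), 80 °C
Reagents that add atoms: none
Why: Suzuki–Miyaura coupling of two ortho-alkoxy aryl partners (each with only one ortho substituent, so no stable axis); basic, non-acidic conditions keep the cis oxolane intact.

Step 14
Reactants: 19 tetra-O-benzyl ether
Product: 20 CNP0344108.1
Conditions: H2 (1 atm), 10% Pd/C, EtOAc/MeOH, rt, stopped at complete debenzylation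
Reagents that add atoms: none
Why: Hydrogenolysis of the four aryl benzyl ethers, which is much faster than cleavage of the benzylic C2–O1 bond under neutral conditions; no stereocentre is touched.

**Compound list**

1 | (4-benzyloxy-3-methoxyphenyl)methanol | COc1cc(CO)ccc1OCc1ccccc1 | starting material
2 | 4-benzyloxy-3-methoxybenzyl bromide | COc1cc(CBr)ccc1OCc1ccccc1 | intermediate
3 | (S)-malic acid | OC(=O)C[C@H](O)C(=O)O | starting material
4 | 2-[(2S,4S)-2-tert-butyl-5-oxo-1,3-dioxolan-4-yl]acetic acid | OC(=O)C[C@@H]1O[C@H](C(C)(C)C)OC1=O | intermediate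
5 | 2-[(2S,4S)-4-(4-benzyloxy-3-methoxybenzyl)-2-tert-butyl-5-oxo-1,3-dioxolan-4-yl]acetic acid | OC(=O)C[C@]1(Cc2ccc(OCc3ccccc3)c(OC)c2)O[C@H](C(C)(C)C)OC1=O | intermediate
6 | (3S)-4-(4-benzyloxy-3-methoxyphenyl)-3-hydroxy-3-(hydroxymethyl)butanoic acid (not isolated) | COc1cc(C[C@@](O)(CO)CC(=O)O)ccc1OCc1ccccc1 | intermediate
7 | (4S)-4-(4-benzyloxy-3-methoxybenzyl)-4-hydroxyoxolan-2-one | COc1cc(C[C@@]2(O)COC(=O)C2)ccc1OCc1ccccc1 | intermediate
8 | 5-bromovanillin (3-bromo-4-hydroxy-5-methoxybenzaldehyde) | COc1cc(C=O)cc(Br)c1O | starting material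
9 | 4-benzyloxy-3-bromo-5-methoxybenzaldehyde | COc1cc(C=O)cc(Br)c1OCc1ccccc1 | intermediate
10 | (3R,4S)-3-[(4-benzyloxy-3-bromo-5-methoxyphenyl)(hydroxy)methyl]-4-(4-benzyloxy-3-methoxybenzyl)-4-hydroxyoxolan-2-one, carbinol epimers | COc1cc(C[C@@]2(O)COC(=O)[C@@H]2C(O)c2cc(OC)c(OCc3ccccc3)c(Br)c2)ccc1OCc1ccccc1 | intermediate
11 | (2S,3R)-3-[(4-benzyloxy-3-bromo-5-methoxyphenyl)(hydroxy)methyl]-2-(4-benzyloxy-3-methoxybenzyl)butane-1,2,4-triol, carbinol epimers | COc1cc(C[C@@](O)(CO)[C@H](CO)C(O)c2cc(OC)c(OCc3ccccc3)c(Br)c2)ccc1OCc1ccccc1 | intermediate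
12 | (2S,3S,4S)-6-benzyloxy-4-(4-benzyloxy-3-bromo-5-methoxyphenyl)-2,3-bis(hydroxymethyl)-7-methoxy-1,2,3,4-tetrahydronaphthalen-2-ol | COc1cc([C@H]2c3cc(OCc4ccccc4)c(OC)cc3C[C@@](O)(CO)[C@@H]2CO)cc(Br)c1OCc1ccccc1 | intermediate
13 | pinacol boronate of 12 | COc1cc([C@H]2c3cc(OCc4ccccc4)c(OC)cc3C[C@@](O)(CO)[C@@H]2CO)cc(B3OC(C)(C)C(C)(C)O3)c1OCc1ccccc1 | intermediate
14 | 1,4-bis-O-triethylsilyl ether of 11 | COc1cc(C[C@@](O)(CO[Si](CC)(CC)CC)[C@H](CO[Si](CC)(CC)CC)C(O)c2cc(OC)c(OCc3ccccc3)c(Br)c2)ccc1OCc1ccccc1 | intermediate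
15 | (2S,3S)-1-(4-benzyloxy-3-bromo-5-methoxyphenyl)-3-(4-benzyloxy-3-methoxybenzyl)-3-hydroxy-4-(triethylsilyloxy)-2-[(triethylsilyloxy)methyl]butan-1-one | COc1cc(C[C@@](O)(CO[Si](CC)(CC)CC)[C@H](CO[Si](CC)(CC)CC)C(=O)c2cc(OC)c(OCc3ccccc3)c(Br)c2)ccc1OCc1ccccc1 | intermediate
16 | cyclic 2-aryl oxocarbenium triflate (not isolated) | COc1cc(C[C@@]2(O)C[O+]=C(c3cc(OC)c(OCc4ccccc4)c(Br)c3)[C@H]2CO[Si](CC)(CC)CC)ccc1OCc1ccccc1.[O-]S(=O)(=O)C(F)(F)F | intermediate
17 | O-triethylsilyl ether of 18 at the hydroxymethyl group (not isolated) | COc1cc(C[C@@]2(O)CO[C@@H](c3cc(OC)c(OCc4ccccc4)c(Br)c3)[C@H]2CO[Si](CC)(CC)CC)ccc1OCc1ccccc1 | intermediate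
18 | (3S,4R,5R)-5-(4-benzyloxy-3-bromo-5-methoxyphenyl)-3-(4-benzyloxy-3-methoxybenzyl)-4-(hydroxymethyl)oxolan-3-ol | COc1cc(C[C@@]2(O)CO[C@@H](c3cc(OC)c(OCc4ccccc4)c(Br)c3)[C@H]2CO)ccc1OCc1ccccc1 | intermediate
19 | tetra-O-benzyl ether of the target | COc1cc(C[C@@]2(O)CO[C@@H](c3cc(OC)c(OCc4ccccc4)c(-c4cc([C@H]5c6cc(OCc7ccccc7)c(OC)cc6C[C@@](O)(CO)[C@@H]5CO)cc(OC)c4OCc4ccccc4)c3)[C@H]2CO)ccc1OCc1ccccc1 | intermediate
20 | CNP0344108.1 | COc1cc(C[C@@]2(O)CO[C@@H](c3cc(OC)c(O)c(-c4cc([C@H]5c6cc(O)c(OC)cc6C[C@@](O)(CO)[C@@H]5CO)cc(OC)c4O)c3)[C@H]2CO)ccc1O | target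

**Count.** Total: 14 steps. Longest linear sequence: 10 steps from (S)-malic acid (steps 2, 3, 4, 6, 7, 10, 11, 12, 13, 14).

**Steps most likely to fail**

Step 6. The risk is poor facial selectivity at the enolate carbon: the aldehyde may enter syn to the arylmethyl group and anti to the alkoxide, as small electrophiles do with simpler β-alkoxide lactone enolates, which would give the C3 epimer. The fallback replaces kinetic by thermodynamic control. It sets out from 10, whatever its C3 composition. Dess–Martin oxidation of the benzylic carbinol should give the β-keto lactone (3S,4S)-3-(4-benzyloxy-3-bromo-5-methoxybenzoyl)-4-(4-benzyloxy-3-methoxybenzyl)-4-hydroxyoxolan-2-one F2. Its C3, now flanked by two carbonyls, is equilibrated (Et3N cat., CH2Cl2, rt) to the isomer with the aroyl group trans to the arylmethyl group and hydrogen-bonded to the C4 hydroxyl. LiBH4 (THF/MeOH, 0 °C) then reduces ketone and lactone and the route is rejoined at tetrol 11.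

Step 12. The risk is that the silane reduces the open-chain ketone, or the β-silyloxy group is lost by elimination, before the silyl ether oxygen engages the carbonyl; acid ionisation of the product is the second danger. The fallback forms the ring first and reduces afterwards. It sets out from tetrol 11. MnO2 (CH2Cl2, rt) should oxidise only the benzylic carbinol, and the hydroxy ketone closes spontaneously through the C5 hydroxyl to the cyclic hemiketal (3S,4S)-2-(4-benzyloxy-3-bromo-5-methoxyphenyl)-4-(4-benzyloxy-3-methoxybenzyl)-3-(hydroxymethyl)oxolane-2,4-diol F1 (anomer mixture), in which the O1–C2 bond is formed by hemiketalisation. Et3SiH/BF3·OEt2 (CH2Cl2/MeCN, −78 °C) then reduces F1 through the same oxocarbenium ion with the same facial bias, and the route is rejoined at 18.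

Step 14. The risk is over-reduction: once the para phenol is unmasked, the benzylic C2–O1 bond of the oxolane may be hydrogenolysed. The fallback avoids hydrogen altogether. It sets out from 19 and uses Lewis-acid benzyl transfer: BCl3 (excess) with pentamethylbenzene as cation scavenger, CH2Cl2, −78 °C, quenched cold with MeOH/NaHCO3, which should give 20 directly. No new compound lies on its way (F0).

Further compounds
F2 | step 6 | (3S,4S)-3-(4-benzyloxy-3-bromo-5-methoxybenzoyl)-4-(4-benzyloxy-3-methoxybenzyl)-4-hydroxyoxolan-2-one | COc1cc(C[C@@]2(O)COC(=O)[C@@H]2C(=O)c2cc(OC)c(OCc3ccccc3)c(Br)c2)ccc1OCc1ccccc1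
F1 | step 12 | (3S,4S)-2-(4-benzyloxy-3-bromo-5-methoxyphenyl)-4-(4-benzyloxy-3-methoxybenzyl)-3-(hydroxymethyl)oxolane-2,4-diol (anomer mixture) | COc1cc(C[C@@]2(O)COC(O)(c3cc(OC)c(OCc4ccccc4)c(Br)c3)[C@H]2CO)ccc1OCc1ccccc1
F0 | step 14 | none | none
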